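A direct plan would join the pieces at ring A–C8 and C7–ring B in one palladium-catalysed conjunctive coupling.
The ring A phenol would be brominated and silylated to bromide A1, and an (E)-propenylboronic ester A2 of a hindered diol would be made from acenaphthoquinone.
3,4-Dimethoxyphenyllithium A3 would be added to A2, the ate complex coupled with A1 under a chiral palladium catalyst, the C–B bond oxidised to silyl ether A4, and the silyl group removed.
Its weakest steps would be:
- Masking and unmasking the phenol: two steps that add no complexity and exist only because the coupling cannot bear a free OH.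
- Building the diol ligand of A2: two further steps spent on atoms that are all discarded.
- The coupling itself: both stereocentres and two C–C bonds would rest on one catalyst-controlled event with an ortho-silyloxy aryl bromide carrying a free allyl group. Heck addition, double-bond migration and direct Suzuki coupling would compete, and it would need t-BuLi at the point where all fragments meet.

**Plan of the new route**
The target is cut first at C7–H (both stereocentres set last, from racemic ketone 6), then at C7–C8 (key), then at C8=C9 (Wittig) and ring A–C8 (ortho-formylation of eugenol 1); C7–ring B is bought in veratraldehyde 5.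
No ring is formed: ring A is elaborated first, ring B enters in step 3, and the two are joined through the chain, not through an aryl–metal coupling.
The enabling feature is the free phenolic OH of ring A, ortho to the ring carbon that bears C8: as the phenoxide of 4 it holds rhodium beside the vinyl group and steers the acyl carbon of 5 (C7) onto benzylic C8.
The OH that a coupling would force one to mask thus becomes the directing group, so no protecting group, boron ligand, aryl halide or organolithium occurs.
The stereocentres are uncoupled from the fragment union: C8–H of 6 lies between the C7 carbonyl and ring A and epimerises under base, so one catalyst-controlled hydrogenation with dynamic kinetic resolution sets C7 and C8 together.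

Key step: step 3

Remark: C7 is the carbinol carbon, C8 the methyl-bearing carbon on ring A and C9 the methyl carbon; 6 and 7 are assumed to need neutral or basic handling, since acid would let the ring A phenol cyclise onto C7.

Step 1
Reactants: 1 eugenol (4-allyl-2-methoxyphenol)
Product: 3 5-allyl-2-hydroxy-3-methoxybenzaldehyde, via 4-allyl-2-(hydroxymethyl)-6-methoxyphenol 2 (not isolated)
Conditions: MgCl2 (1.5 equiv), Et3N (3.75 equiv), (CH2O)n (6.75 equiv), MeCN, reflux; then 1 M HCl
Reagents that add atoms: paraformaldehyde (as formaldehyde), C=O
Why: Casnati–Skattebøl ortho-formylation: the magnesium phenoxide delivers formaldehyde to the only free position ortho to oxygen (the para position carries the allyl group), and the salicyl alkoxide 2 is oxidised to the aldehyde by Oppenauer-type hydride transfer to a second formaldehyde, conditions under which the isolated allyl C=C is inert.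

Step 2
Reactants: 3 5-allyl-2-hydroxy-3-methoxybenzaldehyde
Product: 4 4-allyl-2-methoxy-6-vinylphenol
Conditions: Ph3PCH3Br (2.3 equiv), t-BuOK (2.3 equiv), THF, 0 °C to rt; aq. NH4Cl; stored cold with BHT
Reagents that add atoms: methyltriphenylphosphonium bromide, C[P+](c1ccccc1)(c1ccccc1)c1ccccc1.[Br-]
Why: Wittig methylenation: one equivalent of ylide is spent as base on the phenol and the rest converts the formyl group of the phenoxide into the vinyl group through the oxaphosphetane; no stereocentre or alkene geometry is at stake.

Step 3
Reactants: 4 4-allyl-2-methoxy-6-vinylphenol; 5 3,4-dimethoxybenzaldehyde (veratraldehyde)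
Product: 6 rac-2-(5-allyl-2-hydroxy-3-methoxyphenyl)-1-(3,4-dimethoxyphenyl)propan-1-one
Conditions: 5 (1.5 equiv), [Rh(OMe)(1,5-cyclooctadiene)]2 (2.5 mol%), Cy2PCH2PCy2 (5 mol%), K3PO4 (10 mol%), MeCN, 60 °C, degassed; neutral work-up
Reagents that add atoms: none
Why: Phenol-directed intermolecular alkene hydroacylation: the phenoxide of 4 binds monovalent rhodium, the formyl C–H bond of 5 adds oxidatively to give an acyl hydride of trivalent rhodium, the hydride passes to the terminal vinyl carbon (the future C9) so that rhodium sits on benzylic C8 in a five-membered oxarhodacycle, and C–C reductive elimination joins the acyl carbon (C7) to C8. The closest known reaction is the branched-selective hydroacylation of 2-vinylphenols with non-chelating aryl and alkyl aldehydes under rhodium with a small-bite-angle diphosphine. No ring is closed. C8 is the only new stereocentre and is left racemic on purpose, because its hydrogen lies between the C7 carbonyl and ring A and would not hold a configuration under base; it is set together with C7 in step 4. The step needs branched over linear addition, reaction at the vinyl and not the allyl C=C, and C–C coupling faster than decarbonylation of the acyl hydride; all three rest on the phenoxide oxygen ortho to the vinyl group, which holds the metal beside this alkene only and favours the five-membered metallacycle, while the narrow diphosphine speeds reductive elimination.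

Step 4
Reactants: 6 rac-2-(5-allyl-2-hydroxy-3-methoxyphenyl)-1-(3,4-dimethoxyphenyl)propan-1-one
Product: 7 4-allyl-2-[(1S,2S)-1-(3,4-dimethoxyphenyl)-1-hydroxypropan-2-yl]-6-methoxyphenol (target)
Conditions: trans-RuCl2[(R)-xylbinap][(R)-daipen] (1 mol%; xylbinap = 2,2'-bis[di(3,5-xylyl)phosphino]-1,1'-binaphthyl, daipen = 1,1-bis(4-methoxyphenyl)-3-methylbutane-1,2-diamine), t-BuOK (1.3 equiv), i-PrOH, H2 (8 atm), 25 °C, degassed; aq. NH4Cl; Et3N-treated silica
Reagents that add atoms: none
Why: Noyori-type asymmetric hydrogenation with dynamic kinetic resolution: the excess alkoxide epimerises C8 of 6 through its enolate faster than the chiral hydride–diamine complex of divalent ruthenium reduces the carbonyl group, this antipode of the catalyst (chosen by analogy with aryl alkyl ketones, which it reduces to S carbinols) sets C7 as S, and only the 8S enantiomer can take that hydride in the Felkin–Anh arrangement with ring A anti to the incoming hydride, so the racemate should funnel into the (7S,8S) isomer while the carbonyl-selective catalyst leaves the allyl C=C alone.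

**Compound list**
1 | eugenol (4-allyl-2-methoxyphenol) | C=CCc1ccc(O)c(OC)c1 | starting material
2 | 4-allyl-2-(hydroxymethyl)-6-methoxyphenol | C=CCc1cc(OC)c(O)c(CO)c1 | intermediate
3 | 5-allyl-2-hydroxy-3-methoxybenzaldehyde | C=CCc1cc(OC)c(O)c(C=O)c1 | intermediate
4 | 4-allyl-2-methoxy-6-vinylphenol | C=CCc1cc(OC)c(O)c(C=C)c1 | intermediate
5 | 3,4-dimethoxybenzaldehyde (veratraldehyde) | COc1ccc(C=O)cc1OC | starting material
6 | rac-2-(5-allyl-2-hydroxy-3-methoxyphenyl)-1-(3,4-dimethoxyphenyl)propan-1-one (racemic at C8) | C=CCc1cc(OC)c(O)c(C(C)C(=O)c2ccc(OC)c(OC)c2)c1 | intermediate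
7 | 4-allyl-2-[(1S,2S)-1-(3,4-dimethoxyphenyl)-1-hydroxypropan-2-yl]-6-methoxyphenol | C=CCc1cc(OC)c(O)c([C@H](C)[C@H](O)c2ccc(OC)c(OC)c2)c1 | target

Total steps: 4. Longest linear sequence: 4 (from eugenol 1).

**Steps most likely to fail**

1. Step 3. The rhodium hydride may move the allyl double bond into conjugation, the acyl hydride may lose CO before C–C coupling, the neighbouring methoxy oxygen may tie up the metal as a chelate, or the product phenol may cyclise onto the new ketone with loss of water. The fallback sets out from 3 and returns at 6 without a transition metal. MeMgBr (3 equiv, THF, 0 °C) would convert 3 into 4-allyl-2-(1-hydroxyethyl)-6-methoxyphenol F1. Sodium p-toluenesulfinate in HCO2H–H2O at rt would exchange its benzylic hydroxyl to give 4-allyl-2-methoxy-6-[1-(4-tolylsulfonyl)ethyl]phenol F2. Cs2CO3 would eliminate sulfinate from F2 to the ortho-quinone methide 4-allyl-6-ethylidene-2-methoxycyclohexa-2,4-dien-1-one F3. The Breslow intermediate formed from 5 and the carbene of 3-benzyl-5-(2-hydroxyethyl)-4-methylthiazolium chloride (20 mol%) would add to its ethylidene carbon (Stetter-type acylation of a quinone methide) and give 6.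

2. Step 4. With the substrate present as its phenoxide, epimerisation at C8 may be slower than hydrogenation, so that the reaction turns into a kinetic resolution; the Felkin–Anh preference and the catalyst may also oppose each other, or the base may slowly isomerise the allyl group. The fallback sets out from 6 and returns at 7. Racemic 6 would be reduced without epimerisation under reagent control by a Corey–Bakshi–Shibata reduction [(R)-2-methyl-CBS-oxazaborolidine, catecholborane, toluene, −78 °C, which spares the allyl group]. The 8S ketone should give 7 and the 8R ketone the diastereomer 4-allyl-2-[(1S,2R)-1-(3,4-dimethoxyphenyl)-1-hydroxypropan-2-yl]-6-methoxyphenol F4. The two would be separated by chromatography, and F4 would be returned to 6 by Oppenauer oxidation [Al(Oi-Pr)3, acetone, toluene] for another pass.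

3. Step 1. Formylation may stall because magnesium is chelated between the phenoxide and methoxy oxygens, or the salicyl alcohol stage may condense with a second phenol. The fallback sets out from 1 and returns at 3, introducing the carbon by halogen–metal exchange. Eugenol would be brominated ortho to the hydroxyl (NBS, i-Pr2NH cat., CH2Cl2, 0 °C) to 4-allyl-2-bromo-6-methoxyphenol F5. As its lithium phenoxide, F5 would undergo bromine–lithium exchange (n-BuLi, 2.2 equiv, THF, −78 to 0 °C) and formylation with DMF to give 3 after aq. NH4Cl work-up.

**Further compounds**
F1 | step 3 | 4-allyl-2-(1-hydroxyethyl)-6-methoxyphenol (racemic) | C=CCc1cc(OC)c(O)c(C(C)O)c1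
F2 | step 3 | 4-allyl-2-methoxy-6-[1-(4-tolylsulfonyl)ethyl]phenol (racemic) | C=CCc1cc(OC)c(O)c(C(C)S(=O)(=O)c2ccc(C)cc2)c1
F3 | step 3 | 4-allyl-6-ethylidene-2-methoxycyclohexa-2,4-dien-1-one (ortho-quinone methide, geometry undefined) | CC=C1C=C(CC=C)C=C(OC)C1=O
F4 | step 4 | 4-allyl-2-[(1S,2R)-1-(3,4-dimethoxyphenyl)-1-hydroxypropan-2-yl]-6-methoxyphenol | C=CCc1cc(OC)c(O)c([C@@H](C)[C@H](O)c2ccc(OC)c(OC)c2)c1
F5 | step 1 | 4-allyl-2-bromo-6-methoxyphenol | C=CCc1cc(OC)c(O)c(Br)c1
A1 | direct plan | (4-allyl-2-bromo-6-methoxyphenoxy)(tert-butyl)dimethylsilane | C=CCc1cc(OC)c(O[Si](C)(C)C(C)(C)C)c(Br)c1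
A2 | direct plan | (E)-prop-1-enylboronic ester of cis-1,2-dimethyl-1,2-dihydroacenaphthylene-1,2-diol | C/C=C/B1O[C@]2(C)c3cccc4cccc(c34)[C@]2(C)O1
A3 | direct plan | 3,4-dimethoxyphenyllithium | [Li]c1ccc(OC)c(OC)c1
A4 | direct plan | (1S,2S)-2-[5-allyl-2-(tert-butyldimethylsilyloxy)-3-methoxyphenyl]-1-(3,4-dimethoxyphenyl)propan-1-ol | C=CCc1cc(OC)c(O[Si](C)(C)C(C)(C)C)c([C@H](C)[C@H](O)c2ccc(OC)c(OC)c2)c1
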